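## The problem

The target, 2-(3,5-dihydroxy-4-methoxyphenyl)-5-hydroxy-3,6,7,8-tetramethoxy-4H-chromen-4-one, has no stereocenter. Its difficulty lies in placing eight oxygen substituents on a flavone. Ring A (C4a, C5 to C8, C8a) carries a substituent on every carbon, ring C carries the 3-methoxyl, and ring B is a 3',5'-dihydroxy-4'-methoxyphenyl group. Three hydroxyls (C5, C3', C5') must end free among five methoxyls. The C5 oxygen is peri to the C4 carbonyl and can be singled out late by chelation, but the ring-B pair must be masked from the start. The usual flavone syntheses close ring C through O1–C2 from a 2-hydroxyaryl ketone, which here would be a hexasubstituted benzene that is laborious to assemble. The fully oxygenated ring A is prone to oxidation to quinones, the free ring-B phenols oxidise as phenoxides, the 3- and 5-methoxyls flank a carbonyl and are exposed to Lewis acids, and the pyranone opens in hot hydroxide. The enabling feature is that, once O1 is removed from C8a, ring A is a 2,3,4,5-tetramethoxyphenyl ketone with a single aryl C–H, at the future C8a. That carbon is ortho to the C8 methoxyl and para to the C6 methoxyl, so ring C can be closed by C–H functionalisation without regiochemical choice. The one stereocenter of the open-chain precursor is erased in the closure, so no stereocontrol is needed.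

## Retrosynthesis

**10 to 9.** The two ring-B O–acetyl bonds are cut, so that target 10 comes from diacetate 9. Acetates are preferred to benzyl or silyl ethers because they withdraw electron density from ring B (needed in the ring closure), tolerate Lewis acids, and leave by methanolysis that touches nothing else. The forward step only asks for mild transesterification.

**9 to 8.** The C5 hydroxyl is traced back to a methoxyl (O–CH3 bond), giving pentamethoxyflavone diacetate 8. A free C5 hydroxyl cannot be carried earlier: it would be oxidised in the ring closure, and in the open-chain diketone it would close ring C through the wrong oxygen. A separate protecting group would cost steps and the symmetry of the arene. The forward step must cleave one methoxyl of five; the six-membered chelate between C4=O and O5 provides the discrimination.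

**8 to 7.** The O1–C8a bond is cut, giving the 2-methoxy-1,3-diketone 7. The neighbouring cut O1–C2 would demand a phenol at C8a and hence a hexasubstituted ring A. The chosen cut leaves ring A with a hydrogen there, so 7 has one ring fewer and its ring A derives from a symmetric tetramethoxybenzene. The forward reaction must remove two electrons and two protons from 7, oxidising ring A rather than ring B and forming the C–O bond at the C–H carbon.

**7 to 3 and 6.** The bond between the methoxy-bearing carbon and the ring-B carbonyl (C2–C3 of the flavone) is cut, giving α-methoxy ketone 3 and aroyl chloride 6. The alternative cut on the ring-A side would need a tetramethoxybenzoyl chloride and a ring-B α-methoxyacetophenone, each more than one step from commercial material. The forward step must acylate on carbon, not oxygen, without harming the aryl acetates, which points to soft enolisation.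

**6 to 5 to 4.** The acyl chloride 6 comes from acid 5, and 5 from commercial 3,5-dihydroxy-4-methoxybenzoic acid 4 by acetylation. These are functional-group operations only.

**3 to 1 and 2.** The aryl–carbonyl bond is cut, giving 1,2,3,4-tetramethoxybenzene 1 and methoxyacetyl chloride 2. The two free positions of 1 are equivalent, so a Friedel–Crafts acylation can give only one ketone. The forward step must keep the methoxyl ortho to the new ketone intact.

## Roads not taken

**Alternative 1: biomimetic folding of a polycarbonyl chain.** Ring A is cut at C4a–C8a and ring C at O1–C2, leading back to the acyclic tetraketo ester A1. In the forward step, base would condense the one methylene carbon of A1 (future C4a) onto the ester carbon (future C8a). Enolisation then aromatises ring A, and acid closes ring C with loss of water to give flavone A2.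
- Merits: two rings form in one operation, and the symmetric phloroglucinol intermediate makes the ring-C closure regiochemically indifferent. The C5 hydroxyl arrives free, so no demethylation is needed; in this respect the road is better than the chosen one.
- Weak points: A1 carries five carbonyls and three enolisable methoxy methines. It offers several competing aldol and Claisen modes and can lactonise to a pyranone. Its assembly would take many acylations on labile intermediates. After A2, selective 7-O-methylation and debenzylation are still required, so the end game is no shorter.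
- Comparison: the chosen plan sets against it two intermolecular C–C bond formations from stable aromatic compounds and four steps before the closure.

**Alternative 2: carbene-catalysed benzoin closure.** The C3–C4 bond is cut, leading to dialdehyde A3. A triazolium-derived carbene would turn the ring-A aldehyde into an acyl anion equivalent that adds to the aliphatic aldehyde, giving dihydroflavonol A4.
- Merits: the conditions are mild and metal-free, and intramolecular benzoin closures to 3-hydroxychromanones are an established reaction class. The precedent is better than that of the chosen closure, and this must be conceded.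
- Weak points: the aryl aldehyde of A3 is flanked by two ortho substituents and is electron-rich, so the carbene should prefer the aliphatic aldehyde. That Breslow intermediate carries an α-aryloxy leaving group and can expel it. A4 has two stereocenters that are then destroyed. It still needs dehydrogenation, 3-O-methylation, C5 demethylation and debenzylation, four steps against two, and A3 itself needs a fully substituted salicylaldehyde.
- Comparison: the chosen plan accepts a less precedented closure in exchange for the correct oxidation level, the 3-methoxyl already in place, and a much simpler ring-A building block.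

**Alternative 3: ring B annulated on the chromone.** Ring B is cut at C1'–C6' and C4'–C5', leading to chromonyl enone A5. Dimethyl malonate would add to A5 at C1', and the methoxymethylene carbon would then attack a malonate ester, giving cyclohexanedione A6.
- Merits: the ring-B oxygen pattern arrives differentiated without protecting groups, which the chosen plan needs.
- Weak points: the key step does not address the hard part of the molecule, since the fully methoxylated chromone must already exist. C2 of the chromone is a competing Michael acceptor and could lead to ring opening. A6 still needs ester removal, dehydrogenative aromatisation and C5 demethylation.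
- Comparison: this road is longer in every count.

Key step: step 5

Assumption: compounds 1, 2 and 4 are taken as purchasable. Diketone 7 is a racemate that exists as a keto–enol mixture; its one stereocenter disappears in step 5.

## Route

Step 1
Reactants: 1 1,2,3,4-tetramethoxybenzene; 2 methoxyacetyl chloride
Product: 3 2-methoxy-1-(2,3,4,5-tetramethoxyphenyl)ethan-1-one
Conditions: AlCl3 (1.1 equiv), CH2Cl2, −10 → 0 °C; then ice, 1 M HCl
Reagents that add atoms: none
Why: Friedel–Crafts acylation; the two free positions of 1 are equivalent and each is ortho to one methoxyl and para to another, so only one ketone can form, and low temperature with near-stoichiometric Lewis acid should spare the chelated ortho methoxyl.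

Step 2
Reactants: 4 3,5-dihydroxy-4-methoxybenzoic acid
Product: 5 3,5-bis(acetyloxy)-4-methoxybenzoic acid
Conditions: Ac2O (2.5 equiv), pyridine, 0 °C → rt; then aq. HCl
Reagents that add atoms: acetic anhydride, CC(=O)OC(C)=O
Why: Standard O-acetylation of phenols by nucleophilic acyl substitution; the carboxyl group emerges free from the aqueous acidic work-up.

Step 3
Reactants: 5 3,5-bis(acetyloxy)-4-methoxybenzoic acid
Product: 6 3,5-bis(acetyloxy)-4-methoxybenzoyl chloride
Conditions: (COCl)2, DMF (cat.), CH2Cl2, 0 °C → rt; evaporate, use crude
Reagents that add atoms: oxalyl chloride, O=C(Cl)C(=O)Cl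
Why: Acid chloride formation through the Vilsmeier-type chloroiminium catalyst; aryl acetates and the methyl ether are inert and the by-products are gases.

Step 4
Reactants: 3 2-methoxy-1-(2,3,4,5-tetramethoxyphenyl)ethan-1-one; 6 3,5-bis(acetyloxy)-4-methoxybenzoyl chloride
Product: 7 2-methoxy-5-[2-methoxy-3-oxo-3-(2,3,4,5-tetramethoxyphenyl)propanoyl]-1,3-phenylene diacetate (racemic, keto–enol mixture)
Conditions: MgBr2·OEt2 (2.5 equiv), i-Pr2NEt (3 equiv), CH2Cl2, 0 °C → rt; then 1 M HCl
Reagents that add atoms: none
Why: Crossed Claisen-type C-acylation by soft enolisation: magnesium chelates the ketone and its α-methoxyl, the amine deprotonates, and the magnesium enolate is acylated on carbon and held as the diketonate chelate, under conditions too mild to cleave aryl acetates; the new stereocenter is formed racemic and is removed in step 5.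

Step 5
Reactants: 7 2-methoxy-5-[2-methoxy-3-oxo-3-(2,3,4,5-tetramethoxyphenyl)propanoyl]-1,3-phenylene diacetate
Product: 8 2-methoxy-5-(3,5,6,7,8-pentamethoxy-4-oxo-4H-chromen-2-yl)-1,3-phenylene diacetate
Conditions: undivided cell, graphite anode, Pt cathode, n-Bu4NBF4 (0.1 M), 1,1,1,3,3,3-hexafluoropropan-2-ol (HFIP), constant current 5 mA cm−2, about 2.2 F mol−1, rt
Reagents that add atoms: none
Why: Proposed new method: the tetramethoxyphenyl ketone of 7 is its most electron-rich π-system and should lose one electron at the anode to a radical cation that HFIP stabilises and does not trap; the enol whose hydroxyl sits on the ring-B side then adds through oxygen to the only C–H carbon of ring A (ortho to the ketone, ortho to one methoxyl, para to another), and loss of a second electron and two protons, with hydrogen evolved at the cathode and electrogenerated hexafluoroisopropoxide as base, gives the aromatic chromone. The closest known reaction types are anodic and FeCl3-mediated dehydrogenative aryl C–O cyclisations of tethered oxygen nucleophiles (coumestans from 3-aryl-4-hydroxycoumarins, benzocoumarins from biaryl-2-carboxylic acids); closure of a 4-pyranone by an enol oxygen has not been shown. Ring C closes as a six-membered ring, formally 6-endo-trig with respect to the C4a–C8a bond, after rotation about the C3–C4 bond of the Z-enol. No stereocenter is formed and the one in 7 is erased. Three selectivities are needed: ring A must be oxidised before ring B, which the two acetoxy groups on ring B secure; attack must occur at the C–H carbon and not ipso at the methoxyl-bearing ortho carbon, which is secured because only the C–H adduct can lose a proton and rearomatise under net oxidation while ipso addition is reversible; and the methine between the carbonyls must not be oxidised and trapped, which the non-nucleophilic solvent and a charge limited to about two electrons per molecule favour.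

Step 6
Reactants: 8 2-methoxy-5-(3,5,6,7,8-pentamethoxy-4-oxo-4H-chromen-2-yl)-1,3-phenylene diacetate
Product: 9 5-(5-hydroxy-3,6,7,8-tetramethoxy-4-oxo-4H-chromen-2-yl)-2-methoxy-1,3-phenylene diacetate
Conditions: AlCl3 (4 equiv), MeCN, rt → 50 °C; then cold dil. aq. HCl
Reagents that add atoms: none
Why: Chelation-controlled Lewis-acid ether cleavage, the standard selective 5-O-demethylation of polymethoxyflavones: aluminium bridges C4=O and O5 in a six-membered chelate and chloride removes that methyl, whereas the 3-methoxyl could only form a five-membered chelate and the other methoxyls none; the acetates keep the ring-B oxygens from chelating next to the 4'-methoxyl.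

Step 7
Reactants: 9 5-(5-hydroxy-3,6,7,8-tetramethoxy-4-oxo-4H-chromen-2-yl)-2-methoxy-1,3-phenylene diacetate
Product: 10 2-(3,5-dihydroxy-4-methoxyphenyl)-5-hydroxy-3,6,7,8-tetramethoxy-4H-chromen-4-one (5,3',5'-trihydroxy-3,6,7,8,4'-pentamethoxyflavone)
Conditions: K2CO3 (0.5 equiv), MeOH, 0 °C → rt, N2; AcOH quench
Reagents that add atoms: none
Why: Base-catalysed transesterification (Zemplén-type methanolysis) of the aryl acetates, whose phenoxide leaving groups make them far more reactive than the methyl ethers or the chromone; nitrogen and the acidic quench protect the phenoxides from air oxidation.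

## Compound list

1 | 1,2,3,4-tetramethoxybenzene | COc1ccc(OC)c(OC)c1OC | starting material
2 | methoxyacetyl chloride | COCC(=O)Cl | starting material
3 | 2-methoxy-1-(2,3,4,5-tetramethoxyphenyl)ethan-1-one | COCC(=O)c1cc(OC)c(OC)c(OC)c1OC | intermediate
4 | 3,5-dihydroxy-4-methoxybenzoic acid | COc1c(O)cc(C(=O)O)cc1O | starting material
5 | 3,5-bis(acetyloxy)-4-methoxybenzoic acid | COc1c(OC(C)=O)cc(C(=O)O)cc1OC(C)=O | intermediate
6 | 3,5-bis(acetyloxy)-4-methoxybenzoyl chloride | COc1c(OC(C)=O)cc(C(=O)Cl)cc1OC(C)=O | intermediate
7 | 2-methoxy-5-[2-methoxy-3-oxo-3-(2,3,4,5-tetramethoxyphenyl)propanoyl]-1,3-phenylene diacetate (racemic) | COC(C(=O)c1cc(OC)c(OC)c(OC)c1OC)C(=O)c1cc(OC(C)=O)c(OC)c(OC(C)=O)c1 | intermediate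
8 | 2-methoxy-5-(3,5,6,7,8-pentamethoxy-4-oxo-4H-chromen-2-yl)-1,3-phenylene diacetate | COc1c(OC)c(OC)c2oc(-c3cc(OC(C)=O)c(OC)c(OC(C)=O)c3)c(OC)c(=O)c2c1OC | intermediate
9 | 5-(5-hydroxy-3,6,7,8-tetramethoxy-4-oxo-4H-chromen-2-yl)-2-methoxy-1,3-phenylene diacetate | COc1c(OC)c(OC)c2oc(-c3cc(OC(C)=O)c(OC)c(OC(C)=O)c3)c(OC)c(=O)c2c1O | intermediate
10 | 2-(3,5-dihydroxy-4-methoxyphenyl)-5-hydroxy-3,6,7,8-tetramethoxy-4H-chromen-4-one | COc1c(O)cc(-c2oc3c(OC)c(OC)c(OC)c(O)c3c(=O)c2OC)cc1O | target

## Step count and risk

Total: 7 steps. Longest linear sequence: 6 steps (4 → 5 → 6 → 7 → 8 → 9 → 10); the ring-A branch (1 → 3) joins at step 4.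

**Step 5 (key step).**
- Risk: oxidation may occur at the enolised methine and be followed by trapping at C2, instead of C–O closure.
- Risk: the product may be oxidised further, since its ring A is fully oxygenated and could lose a methyl to give a quinone.
- Risk: enolisation in HFIP may be too slow to keep pace with arene oxidation.
- Fallback (known chemistry, from 3, rejoining at 8): ketone 3 would be brominated at its single aryl C–H with NBS in MeCN to give 1-(2-bromo-3,4,5,6-tetramethoxyphenyl)-2-methoxyethan-1-one F1. Acylation of F1 with 6 under the conditions of step 4 would give 5-[3-(2-bromo-3,4,5,6-tetramethoxyphenyl)-2-methoxy-3-oxopropanoyl]-2-methoxy-1,3-phenylene diacetate F2. F2 would be closed to 8 by copper-catalysed intramolecular Ullmann-type O-arylation of its enolate (CuI, 1,10-phenanthroline, K2CO3, DMF, 90 °C), a known route from 1-(2-bromoaryl)-1,3-diketones to chromones. Brief treatment of the crude product with Ac2O and pyridine would restore any acetate lost to the carbonate. The same O1–C8a bond is formed, at the cost of two steps and a halogen.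

**Step 4.**
- Risk: acylation on the enolate oxygen (enol ester), a second acylation of the diketonate, or acetyl transfer from an aryl acetate, because the nucleophilic carbon is hindered by its methoxyl.
- Fallback (from 6 and 3, rejoining at 7): an aldol–oxidation sequence. Rosenmund hydrogenation of 6 (H2, Pd on BaSO4, 2,6-lutidine, toluene) would give 5-formyl-2-methoxy-1,3-phenylene diacetate F3. Ketone 3 would be converted with TMSOTf and Et3N into trimethyl{[2-methoxy-1-(2,3,4,5-tetramethoxyphenyl)ethenyl]oxy}silane F4 (E/Z mixture). Mukaiyama aldol addition of F4 to F3 (BF3·OEt2, CH2Cl2, −78 °C) would give 5-[1-hydroxy-2-methoxy-3-oxo-3-(2,3,4,5-tetramethoxyphenyl)propyl]-2-methoxy-1,3-phenylene diacetate F5 (racemic mixture of diastereomers). Dess–Martin periodinane would oxidise F5 to 7.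

**Step 1.**
- Risk: cleavage of the methoxyl ortho to the new ketone through aluminium chelation, or loss of carbon monoxide from the methoxyacetyl cation followed by alkylation of the arene.
- Fallback (from 1, rejoining at 3): ortho-lithiation of 1 with n-BuLi and TMEDA in THF at 0 °C would give (2,3,4,5-tetramethoxyphenyl)lithium F6. F6 would be acylated at −78 °C with commercial N,2-dimethoxy-N-methylacetamide (the Weinreb amide of methoxyacetic acid) and quenched with aqueous NH4Cl to give 3. No Lewis acid is involved.

**Step 6.**
- Risk: further demethylation at C6 or C3 once the C5 aluminium phenoxide has formed, or loss of an acetate followed by chelation-assisted cleavage of the 4'-methoxyl.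
- Fallback (from 3, rejoining at 9): the C5 oxygen would be differentiated from the outset. BCl3 (CH2Cl2, −78 → 0 °C) would cleave the methoxyl ortho to the ketone of 3 to give 1-(2-hydroxy-3,4,5-trimethoxyphenyl)-2-methoxyethan-1-one F7. Alkylation with 2-bromopropane and K2CO3 in DMF would give 2-methoxy-1-[3,4,5-trimethoxy-2-(propan-2-yloxy)phenyl]ethan-1-one F8. Acylation with 6 as in step 4 would give 2-methoxy-5-{2-methoxy-3-oxo-3-[3,4,5-trimethoxy-2-(propan-2-yloxy)phenyl]propanoyl}-1,3-phenylene diacetate F9. Anodic closure as in step 5 would give 2-methoxy-5-[3,6,7,8-tetramethoxy-4-oxo-5-(propan-2-yloxy)-4H-chromen-2-yl]-1,3-phenylene diacetate F10. BCl3 at −78 °C removes the peri isopropyl ether far faster than any methyl ether and would give 9. This fallback reuses the step 5 closure on F9.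

## Further compounds

F1 | step 5 | 1-(2-bromo-3,4,5,6-tetramethoxyphenyl)-2-methoxyethan-1-one | COCC(=O)c1c(Br)c(OC)c(OC)c(OC)c1OC
F2 | step 5 | 5-[3-(2-bromo-3,4,5,6-tetramethoxyphenyl)-2-methoxy-3-oxopropanoyl]-2-methoxy-1,3-phenylene diacetate (racemic) | COC(C(=O)c1c(Br)c(OC)c(OC)c(OC)c1OC)C(=O)c1cc(OC(C)=O)c(OC)c(OC(C)=O)c1
F3 | step 4 | 5-formyl-2-methoxy-1,3-phenylene diacetate | COc1c(OC(C)=O)cc(C=O)cc1OC(C)=O
F4 | step 4 | trimethyl{[2-methoxy-1-(2,3,4,5-tetramethoxyphenyl)ethenyl]oxy}silane (E/Z mixture) | COC=C(O[Si](C)(C)C)c1cc(OC)c(OC)c(OC)c1OC
F5 | step 4 | 5-[1-hydroxy-2-methoxy-3-oxo-3-(2,3,4,5-tetramethoxyphenyl)propyl]-2-methoxy-1,3-phenylene diacetate (racemic mixture of diastereomers) | COC(C(=O)c1cc(OC)c(OC)c(OC)c1OC)C(O)c1cc(OC(C)=O)c(OC)c(OC(C)=O)c1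
F6 | step 1 | (2,3,4,5-tetramethoxyphenyl)lithium | [Li]c1cc(OC)c(OC)c(OC)c1OC
F7 | step 6 | 1-(2-hydroxy-3,4,5-trimethoxyphenyl)-2-methoxyethan-1-one | COCC(=O)c1cc(OC)c(OC)c(OC)c1O
F8 | step 6 | 2-methoxy-1-[3,4,5-trimethoxy-2-(propan-2-yloxy)phenyl]ethan-1-one | COCC(=O)c1cc(OC)c(OC)c(OC)c1OC(C)C
F9 | step 6 | 2-methoxy-5-{2-methoxy-3-oxo-3-[3,4,5-trimethoxy-2-(propan-2-yloxy)phenyl]propanoyl}-1,3-phenylene diacetate (racemic) | COC(C(=O)c1cc(OC)c(OC)c(OC)c1OC(C)C)C(=O)c1cc(OC(C)=O)c(OC)c(OC(C)=O)c1
F10 | step 6 | 2-methoxy-5-[3,6,7,8-tetramethoxy-4-oxo-5-(propan-2-yloxy)-4H-chromen-2-yl]-1,3-phenylene diacetate | COc1c(OC)c(OC)c2oc(-c3cc(OC(C)=O)c(OC)c(OC(C)=O)c3)c(OC)c(=O)c2c1OC(C)C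
A1 | alternative 1 | methyl 9-[3,5-bis(benzyloxy)-4-methoxyphenyl]-2,4,8-trimethoxy-3,5,7,9-tetraoxononanoate (mixture of stereoisomers and enol forms) | COC(=O)C(OC)C(=O)C(OC)C(=O)CC(=O)C(OC)C(=O)c1cc(OCc2ccccc2)c(OC)c(OCc2ccccc2)c1
A2 | alternative 1 | 2-[3,5-bis(benzyloxy)-4-methoxyphenyl]-5,7-dihydroxy-3,6,8-trimethoxy-4H-chromen-4-one | COc1c(O)c(OC)c2oc(-c3cc(OCc4ccccc4)c(OC)c(OCc4ccccc4)c3)c(OC)c(=O)c2c1O
A3 | alternative 2 | 2-{1-[3,5-bis(benzyloxy)-4-methoxyphenyl]-2-oxoethoxy}-3,4,5,6-tetramethoxybenzaldehyde (racemic) | O=CC(Oc1c(C=O)c(OC)c(OC)c(OC)c1OC)c1cc(OCc2ccccc2)c(OC)c(OCc2ccccc2)c1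
A4 | alternative 2 | 2-[3,5-bis(benzyloxy)-4-methoxyphenyl]-3-hydroxy-5,6,7,8-tetramethoxychroman-4-one (racemic mixture of diastereomers) | COc1c(OC)c(OC)c2c(c1OC)OC(c1cc(OCc3ccccc3)c(OC)c(OCc3ccccc3)c1)C(O)C2=O
A5 | alternative 3 | (E)-1-methoxy-4-(3,5,6,7,8-pentamethoxy-4-oxo-4H-chromen-2-yl)but-3-en-2-one | COCC(=O)/C=C/c1oc2c(OC)c(OC)c(OC)c(OC)c2c(=O)c1OC
A6 | alternative 3 | methyl 5-methoxy-4,6-dioxo-2-(3,5,6,7,8-pentamethoxy-4-oxo-4H-chromen-2-yl)cyclohexane-1-carboxylate (racemic mixture of diastereomers and enol forms) | COC(=O)C1C(=O)C(OC)C(=O)CC1c1oc2c(OC)c(OC)c(OC)c(OC)c2c(=O)c1OC
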